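Slowness is what we have to reckon with: in larch, charged as dawn is, 35% of the starting material still stands at 30.0 h. So we work with the fraction left, and first ask which number has to be known well.

| setting | larch | oak | birch | alder | spring | midnight | dawn | dusk |
|---|---|---|---|---|---|---|---|---|
| starting material | 0.052 M | 0.052 M | 0.052 M | 0.026 M | 0.052 M (fed, over 25 h) | 0.052 M | 0.052 M | 0.052 M |
| partner | 2.5 equiv | 1.2 equiv | 5 equiv | 2.5 equiv | 2.50 equiv | 2.50 equiv (in portions, 4, over 25 h) | 2.50 equiv | 2.50 equiv (fed, over 25 h) |
| remark | run made earlier | run made earlier | run made earlier | run made earlier | all else is in the flask from the start; the feed brings no volume worth counting | first portion at the start, last at 25 h | everything together at the start | all else is in the flask from the start; the feed brings no volume worth counting |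
| time |  |  |  |  | 30 h | 30 h | 30 h | 30 h |

| run | time / h | mono adduct / % | starting material / % |
|---|---|---|---|
| larch | 2.00 | 6 | 95 |
| larch | 6.00 | 18 | 80 |
| larch | 10.0 | 29 | 71 |
| larch | 15.0 | 39 | 59 |
| larch | 25.0 | 54 | 45 |
| larch | 30.0 | 59 | 35 |
| oak | 1.50 | 1 | 97 |
| oak | 5.00 | 8 | 90 |
| oak | 8.00 | 14 | 88 |
| oak | 12.0 | 15 | 82 |
| oak | 20.0 | 26 | 70 |
| oak | 25.0 | 32 | 67 |
| birch | 1.50 | 9 | 87 |
| birch | 5.00 | 27 | 71 |
| birch | 8.00 | 45 | 55 |
| birch | 12.0 | 54 | 41 |
| birch | 20.0 | 70 | 25 |
| birch | 25.0 | 79 | 20 |
| alder | 5.00 | 9 | 96 |
| alder | 10.0 | 17 | 85 |
| alder | 15.0 | 22 | 78 |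
| alder | 20.0 | 27 | 70 |
| alder | 25.0 | 36 | 62 |

(standard deviation of a reading: 1.5 percentage points)

- the flask with the highest amount of mono adduct, in percent of the starting material charged ("all alike" if they lie within 1.5 percentage points) (spring / midnight / dawn / dusk / all alike)
- final mono adduct, as a percentage of the starting material charged, in spring
- final mono adduct, as a percentage of the starting material charged, in midnight
- final mono adduct, as a percentage of the starting material charged, in dawn
- final mono adduct, as a percentage of the starting material charged, in dusk

The side products matter little: in larch at 25.0 h, mono adduct and starting material sum to 99.0%. That sum has the crystals in it, since they are counted in mono adduct. The rate does matter. In larch at 15.0 h, 59% is left and partner has averaged 91.8% of its charge, which gives 26.1 h as the lifetime of starting material against the whole partner charge, a pseudo-first-order lifetime. The logarithm of the fraction left falls by the partner-hours seen, divided by this lifetime. One scatter on that reading shifts the lifetime by 4.82%.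

For dawn we reckon 36.8% left, so 63.2% mono adduct, and that shift moves it by 1.8 percentage points. Dusk and midnight both offer 17.5 h of partner-hours before use. Taking off what is consumed leaves 57.2% of the starting material, so 42.8% mono adduct. For spring, averaging the fed slices over their own times gives 55.9% left, so 44.1% mono adduct.

The forecast names dawn, with 62.5% (58% to 66%) against 44%, 44.5% and 45% for spring, midnight and dusk, its dusk standing 2.2 points above ours, and its ground is “Dosing lowers the concentration product, so it costs conversion”.

Dawn gives 59.9% mono adduct, more than spring with 41.3%, midnight with 42.4% and dusk with 42.8%.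

    starting material + partner → mono adduct (k = 0.290 L mol⁻¹ h⁻¹)
    partner + mono adduct → bis adduct (k = 0.200 L mol⁻¹ h⁻¹)
    crystals ⇌ mono adduct, rate k3*(cs3 - [mono adduct]) while solid is left; crystals form when [mono adduct] > cs3 (solubility = 0.780 mM, k = 5.50 h⁻¹)
    mono adduct ⇌ isomer of the product (K = 0.440, k = 0.0200 h⁻¹)

At 30 h, dawn still holds 38.3% of its starting material and 74.8% of its partner. With that partner as the end of a straight fall, our lifetime gives 36.6% left in dawn. In the neighbour charged at 0.031 M, the lifetime grows to 43.8 h, and with its 81.4% of partner at the end we reckon 53.7% left. That neighbour holds 54.7% starting material at 30 h.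

The readings stem from a simulated flask for an exercise.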